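8.2 % of the charge was already isomer of the product at the first reading of the violet run, 1.00 min in, and the later readings stayed between 7.8 % and 8.3 %.

| flask | starting material | remark | time |
|---|---|---|---|
| violet | 5 mM | the very flask that is asked about, followed so far |  |
| flask | 5.0 mM |  | 20 min |

violet run (percent of the starting material charged)

| time / min | isomer of the product / % | target / % |
|---|---|---|
| 1.00 | 8.2 | 85.8 |
| 2.50 | 7.8 | 89.8 |
| 3.00 | 8.3 | 89.7 |
| 5.00 | 8.1 | 88.9 |
| 6.00 | 8.0 | 89.2 |
| 8.00 | 7.9 | 88.9 |

(standard deviation of a reading: 0.3 percentage points)



- ratio of isomer of the product to target at 0.50 s
- ratio of isomer of the product to target at 25 s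
- ratio of isomer of the product to target at 20 min
- which of isomer of the product and target there is more of at 20 min

So I asked first how the charge divides. I took the branch ratio b, isomer of the product over target in the readings at 2.50 min and 3.00 min, 0.0897. The first reading gave 0.0956, but that was one reading with target still rising, so I kept b for both early times.

Next I asked whether the ratio moves later. Between the readings at 2.50 min and 3.00 min and those at 6.00 min and 8.00 min, target fell at d, 0.00165 /min as a fraction of the charge. Over 20 min that is a small correction, 3.29 % of the charge, so I reckoned just that: b divided by the fraction of the target plateau kept gave 0.0931.

Last, could that loss turn the lead? It is far smaller than the gap between the two products, so I kept target ahead.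

The forecast gave 0.11, 0.095 and 0.09, with target ahead, holding that “the slight target drift is within scatter”. It stood above my reckoning at both early times and below it at 20 min.

The flask gave 0.0902, 0.0902 and 0.0953, with target ahead, 85.5 % against 8.15 %.

    starting material ⇌ other conformer, settled at all times (K = 0.160)
    starting material → target (k = 0.0550 /s)
    other conformer → isomer of the product (k = 0.0310 /s)
    target → over-reaction product (k = 4.70 × 10⁻⁵ /s)
    2 other conformer → self-condensation product (k = 8.40 /M/s)

The ratio at 20 min depended on the length of the run: the half-life of target by its passing into over-reaction product, 4.1 h, is far longer than 20 min. A run ten times as long gave 0.158. I carried b, 0.0897, to the neighbour flask with 20 mM of starting material, which gave 0.0902 at 0.50 s and 0.0953 at 20 min, while its self-condensation product, counted as two, stood at 5.72 %.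

(The earlier runs and the new flask are simulated with made-up constants, noise included.)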